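**Retrosynthetic overview**
1. C13–OOH (last step): stereoconvergent perhydrolysis of tertiary allylic alcohol 15, running through the 8α,13-cyclic ether 16, which H2O2 opens at C13 with inversion.
2. 15 ⇒ cross-metathesis of vinyl carbinol 12 with (S)-vinylbutenolide 14; 12 ⇒ vinyl addition to methyl ketone 11.
3. 6α-OH and C18 methyl ester ⇒ carboxylate-directed C6–H lactonization of acid 9 (new C6–O bond), then methanolysis.
4. Decalin ⇒ epoxy-alcohol-initiated, ketone-terminated bicyclization of 3; 3 ⇒ farnesylacetone by SeO2 oxidation and Sharpless epoxidation.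
5. Ring order: ring A, then ring B (one cascade, step 3, with a transient pyran ring); γ-lactone bridge C18–O–C6 (step 7, opened in step 8); butenolide (step 10).

Assumption: (5E,9E)-farnesylacetone (1) and 5-hydroxy-4-methylfuran-2(5H)-one (13) are bought; labdane numbering is used for the decalin intermediates (normal series: 5α-H, 9α-H, 10β-CH3; C18 is the 4α substituent).

**Step 1**
Reactants: 1 (5E,9E)-6,10,14-trimethylpentadeca-5,9,13-trien-2-one (farnesylacetone)
Product: 2 (5E,9E,13E)-15-hydroxy-6,10,14-trimethylpentadeca-5,9,13-trien-2-one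
Conditions: SeO2 (0.1 equiv), salicylic acid (0.1 equiv), t-BuOOH (3 equiv), CH2Cl2, 0 °C to rt, stopped at partial conversion, 1 recovered
Reagents that add atoms: tert-butyl hydroperoxide, CC(C)(C)OO
Why: SeO2-catalysed allylic hydroxylation (Sharpless–Umbreit; ene reaction then [2,3]-shift) is fastest at the terminal isopropylidene and specific for its (E)-methyl group, and the methyl ketone is left alone at room temperature.

**Step 2**
Reactants: 2 (5E,9E,13E)-15-hydroxy-6,10,14-trimethylpentadeca-5,9,13-trien-2-one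
Product: 3 (5E,9E)-12-[(2S,3S)-3-(hydroxymethyl)-3-methyloxiran-2-yl]-6,10-dimethyldodeca-5,9-dien-2-one
Conditions: Ti(OiPr)4 (10 mol%), L-(+)-diethyl tartrate (12 mol%), t-BuOOH (2 equiv), 4 Å molecular sieves, CH2Cl2, −20 °C
Reagents that add atoms: tert-butyl hydroperoxide, CC(C)(C)OO
Why: Sharpless asymmetric epoxidation touches only the allylic-alcohol double bond, and the L-(+)-tartrate catalyst gives the (2S,3S)-epoxide (the counterpart of (3S)-2,3-oxidosqualene), which later fixes the absolute configuration of the whole decalin.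

**Step 3**
Reactants: 3 (5E,9E)-12-[(2S,3S)-3-(hydroxymethyl)-3-methyloxiran-2-yl]-6,10-dimethyldodeca-5,9-dien-2-one
Product: 5 3β,8α,18-trihydroxy-14,15-dinorlabdan-13-one, via cyclic enol ether 4 (not isolated)
Conditions: MeAlCl2 (3 equiv), CH2Cl2, −78 °C; then 1 M HCl, THF, 0 °C
Reagents that add atoms: water, O
Why: Lewis-acid-triggered, epoxide-initiated cation–olefin bicyclization (Stork–Eschenmoser chair–chair folding) opens the epoxide at C4 with inversion so that the former (E)-CH2OH becomes the equatorial 4α group, closes ring A then ring B with 5α-H, 10β-CH3 and 9α-H, the ketone oxygen ends the cascade from the equatorial side (8α-O), and mild acid hydrolyses the enol ether.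

**Step 4**
Reactants: 5 3β,8α,18-trihydroxy-14,15-dinorlabdan-13-one
Product: 6 3β,18-O-thiocarbonyl-8α-hydroxy-14,15-dinorlabdan-13-one (cyclic thionocarbonate)
Conditions: 1,1'-thiocarbonyldiimidazole (1.3 equiv), DMAP (cat.), THF, 65 °C
Reagents that add atoms: 1,1'-thiocarbonyldiimidazole, S=C(n1ccnc1)n1ccnc1
Why: Thiocarbonylation of the trans-diequatorial 3β,18-diol closes a six-membered cyclic thionocarbonate, while the hindered tertiary 8-OH does not acylate.

**Step 5**
Reactants: 6 3β,18-O-thiocarbonyl-8α-hydroxy-14,15-dinorlabdan-13-one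
Product: 8 8α,18-dihydroxy-14,15-dinorlabdan-13-one, via stannyl thiocarbonate 7 (not isolated)
Conditions: Bu3SnH (2 equiv), AIBN (0.2 equiv), toluene, 110 °C; then K2CO3 (cat.), MeOH/H2O, rt
Reagents that add atoms: none
Why: Barton–McCombie radical deoxygenation of a cyclic thionocarbonate: the stannyl radical adds to C=S, the C–O bond to the secondary carbon C3 fragments in preference to the primary one, the C3 radical takes hydrogen from Bu3SnH, and mild hydrolysis frees the 18-OH.

**Step 6**
Reactants: 8 8α,18-dihydroxy-14,15-dinorlabdan-13-one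
Product: 9 8α-hydroxy-13-oxo-14,15-dinorlabdan-18-oic acid
Conditions: TEMPO (10 mol%), NaOCl (5 mol%), NaClO2 (2.5 equiv), MeCN/phosphate buffer pH 6.7, 35 °C
Reagents that add atoms: sodium chlorite, [Na+].[O-]Cl=O
Why: TEMPO/chlorite (Zhao–Anelli) oxidation takes the primary neopentyl alcohol to the acid through the aldehyde; the tertiary alcohol and the ketone are inert and C4 carries no hydrogen to epimerise.

**Step 7**
Reactants: 9 8α-hydroxy-13-oxo-14,15-dinorlabdan-18-oic acid
Product: 10 8α-hydroxy-13-oxo-14,15-dinorlabdan-18,6α-olide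
Conditions: [Mn(OTf)2(pdp)] (2 mol%, one enantiomer, matched to acid 9), 30% aq. H2O2 (2 equiv, slow addition), (CF3)2CHOH, 0 °C
Reagents that add atoms: none
Why: Carboxylate-directed manganese-catalysed γ-C(sp3)–H lactonization (hydrogen abstraction by the carboxylate-bound high-valent manganese oxo species, then C–O rebound): the equatorial 4α-carboxyl reaches only the peri 6α-hydrogen, so the new C6–O bond is α.

**Step 8**
Reactants: 10 8α-hydroxy-13-oxo-14,15-dinorlabdan-18,6α-olide
Product: 11 methyl 6α,8α-dihydroxy-13-oxo-14,15-dinorlabdan-18-oate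
Conditions: NaOMe (0.3 equiv), MeOH, 0 °C to rt; AcOH quench
Reagents that add atoms: methanol, CO
Why: Base-catalysed methanolysis (transesterification) opens the strained, doubly trans-fused γ-lactone and leaves the 6α-OH and hindered 18-methyl ester of the target, with no stereocenter touched.

**Step 9**
Reactants: 11 methyl 6α,8α-dihydroxy-13-oxo-14,15-dinorlabdan-18-oate
Product: 12 methyl 6α,8α,13-trihydroxylabd-14-en-18-oate (13RS)
Conditions: CH2=CHMgBr (4 equiv), THF, −78 to 0 °C; then H2O
Reagents that add atoms: vinylmagnesium bromide, C=C[Mg]Br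
Why: Grignard 1,2-addition to the methyl ketone; the neopentyl ester is too hindered to react at low temperature, and C13 forms as a roughly 1:1 epimer mixture that is carried on because step 12 is stereoconvergent.

**Step 10**
Reactants: 13 5-hydroxy-4-methylfuran-2(5H)-one
Product: 14 (S)-4-methyl-5-vinylfuran-2(5H)-one
Conditions: Zn(CH=CH2)2 (2.5 equiv), (−)-MIB [(2S)-3-exo-morpholinoisoborneol, 10 mol%], toluene, 0 °C; then 1 M HCl
Reagents that add atoms: divinylzinc, C=C[Zn]C=C
Why: Amino-alcohol-catalysed enantioselective vinylzinc addition (Oppolzer–Nugent type) to the open-chain (Z)-formyl carboxylate released from the pseudo-acid on deprotonation; Si-face attack sets the (S)-carbinol and acid work-up closes the butenolide.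

**Step 11**
Reactants: 12 methyl 6α,8α,13-trihydroxylabd-14-en-18-oate (13RS); 14 (S)-4-methyl-5-vinylfuran-2(5H)-one (3 equiv)
Product: 15 methyl (14E)-6α,8α,13-trihydroxy-15-[(2S)-3-methyl-5-oxo-2,5-dihydrofuran-2-yl]labd-14-en-18-oate (13RS)
Conditions: second-generation Hoveyda–Grubbs catalyst [RuCl2(SIMes)(=CH-C6H4-2-OiPr), 5 mol%], CH2Cl2, 40 °C
Reagents that add atoms: none
Why: Olefin cross-metathesis of two monosubstituted allylic olefins gives the (E)-1,2-disubstituted alkene under thermodynamic control; free hydroxyls are tolerated and the trisubstituted, electron-poor butenolide double bond does not take part.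

**Step 12**
Reactants: 15 methyl (14E)-6α,8α,13-trihydroxy-15-[(2S)-3-methyl-5-oxo-2,5-dihydrofuran-2-yl]labd-14-en-18-oate (13RS)
Product: 17 methyl (13R,14E)-13-hydroperoxy-6α,8α-dihydroxy-15-[(2S)-3-methyl-5-oxo-2,5-dihydrofuran-2-yl]labd-14-en-18-oate (CNP0128148.1), via cyclic ether 16 (not isolated)
Conditions: anhydrous H2O2 (ca. 3 M in Et2O, 30 equiv), Sc(OTf)3 (5 mol%), CH2Cl2/Et2O, −30 °C; NaHCO3 quench at partial conversion; recovered 16 resubmitted
Reagents that add atoms: hydrogen peroxide, OO
Why: Proposed new method: the Lewis acid ionises either C13 epimer to the same tertiary allyl cation (C14=C15 stays E, the C15 end is deactivated by the lactone oxygen), which the 8α-hydroxyl captures reversibly as the chair pyran ether 16 with the 13-methyl equatorial and the alkenyl arm axial (the preference seen when sclareol closes to 13-epi-manoyl oxide); excess H2O2 then attacks the acid-activated C13–O8 bond from the face opposite to O8 (inversion), giving the (13R)-hydroperoxide and releasing the 8α-OH, so the neighbouring oxygen that would otherwise be a dead end becomes the stereocontrol element; the closest known reactions are acid-catalysed perhydrolysis of tertiary alcohols and Lewis-acid opening of oxetanes and epoxides by H2O2 with inversion at a tertiary carbon, not yet shown for an unstrained allylic ether or as a stereoconvergent process.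

**Compound list**
1 | (5E,9E)-6,10,14-trimethylpentadeca-5,9,13-trien-2-one (farnesylacetone) | CC(=O)CC/C=C(\C)CC/C=C(\C)CCC=C(C)C | starting material
2 | (5E,9E,13E)-15-hydroxy-6,10,14-trimethylpentadeca-5,9,13-trien-2-one | CC(=O)CC/C=C(\C)CC/C=C(\C)CC/C=C(\C)CO | intermediate
3 | (5E,9E)-12-[(2S,3S)-3-(hydroxymethyl)-3-methyloxiran-2-yl]-6,10-dimethyldodeca-5,9-dien-2-one | OC[C@]1(C)O[C@H]1CC/C(C)=C/CC/C(C)=C/CCC(C)=O | intermediate
4 | 8α,13-epoxy-14,15-dinorlabd-12-ene-3β,18-diol (cyclic enol ether, not isolated) | OC[C@]1(C)[C@@H](O)CC[C@@]2(C)[C@H]1CC[C@@]1(C)OC(C)=CC[C@@H]12 | intermediate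
5 | 3β,8α,18-trihydroxy-14,15-dinorlabdan-13-one | OC[C@]1(C)[C@@H](O)CC[C@@]2(C)[C@H]1CC[C@@](C)(O)[C@@H]2CCC(C)=O | intermediate
6 | 3β,18-cyclic thionocarbonate of 5 | S=C1OC[C@]2(C)[C@@H](O1)CC[C@@]3(C)[C@H]2CC[C@@](C)(O)[C@@H]3CCC(C)=O | intermediate
7 | 18-O-[(tributylstannylsulfanyl)carbonyl] derivative of 8 (stannyl thiocarbonate, not isolated) | O=C(OC[C@]1(C)CCC[C@@]2(C)[C@H]1CC[C@@](C)(O)[C@@H]2CCC(C)=O)S[Sn](CCCC)(CCCC)CCCC | intermediate
8 | 8α,18-dihydroxy-14,15-dinorlabdan-13-one | OC[C@]1(C)CCC[C@@]2(C)[C@H]1CC[C@@](C)(O)[C@@H]2CCC(C)=O | intermediate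
9 | 8α-hydroxy-13-oxo-14,15-dinorlabdan-18-oic acid | OC(=O)[C@]1(C)CCC[C@@]2(C)[C@H]1CC[C@@](C)(O)[C@@H]2CCC(C)=O | intermediate
10 | 8α-hydroxy-13-oxo-14,15-dinorlabdan-18,6α-olide | O=C1[C@]2(C)CCC[C@@]3(C)[C@H]2[C@@H](O1)C[C@@](C)(O)[C@@H]3CCC(C)=O | intermediate
11 | methyl 6α,8α-dihydroxy-13-oxo-14,15-dinorlabdan-18-oate | COC(=O)[C@]1(C)CCC[C@@]2(C)[C@H]1[C@@H](O)C[C@@](C)(O)[C@@H]2CCC(C)=O | intermediate
12 | methyl 6α,8α,13-trihydroxylabd-14-en-18-oate (13RS, both epimers) | COC(=O)[C@]1(C)CCC[C@@]2(C)[C@H]1[C@@H](O)C[C@@](C)(O)[C@@H]2CCC(C)(O)C=C | intermediate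
13 | 5-hydroxy-4-methylfuran-2(5H)-one | CC1=CC(=O)OC1O | starting material
14 | (S)-4-methyl-5-vinylfuran-2(5H)-one | C=C[C@@H]1OC(=O)C=C1C | intermediate
15 | methyl (14E)-6α,8α,13-trihydroxy-15-[(2S)-3-methyl-5-oxo-2,5-dihydrofuran-2-yl]labd-14-en-18-oate (13RS) | COC(=O)[C@]1(C)CCC[C@@]2(C)[C@H]1[C@@H](O)C[C@@](C)(O)[C@@H]2CCC(C)(O)/C=C/[C@@H]1OC(=O)C=C1C | intermediate
16 | methyl (13S,14E)-8α,13-epoxy-6α-hydroxy-15-[(2S)-3-methyl-5-oxo-2,5-dihydrofuran-2-yl]labd-14-en-18-oate (cyclic ether, not isolated) | COC(=O)[C@]1(C)CCC[C@@]2(C)[C@H]1[C@@H](O)C[C@@]1(C)O[C@](C)(/C=C/[C@@H]3OC(=O)C=C3C)CC[C@@H]12 | intermediate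
17 | methyl (13R,14E)-13-hydroperoxy-6α,8α-dihydroxy-15-[(2S)-3-methyl-5-oxo-2,5-dihydrofuran-2-yl]labd-14-en-18-oate (CNP0128148.1) | COC(=O)[C@]1(C)CCC[C@@]2(C)[C@H]1[C@@H](O)C[C@@](C)(O)[C@@H]2CC[C@](C)(/C=C/[C@@H]1OC(=O)C=C1C)OO | target

**Step count**
Total: 12 steps. Longest linear sequence: 11 steps (1–9, 11, 12); step 10 is the side branch.

**Steps most likely to fail**

Step 12 (the proposed new step). The ether 16 may be the thermodynamic sink. The facial preference rests on an analogy with sclareol closing mainly to 13-epi-manoyl oxide, recalled and not checked, and could be modest (perhaps 4:1, my estimate). The allylic hydroperoxide can also undergo acid-induced Hock cleavage. The fallback uses only known chemistry; it sets out from ketone 11 and comes back at target 17. Ketone 11 is methylenated with Ph3P=CH2 in THF to methyl 6α,8α-dihydroxy-15-norlabd-13-en-18-oate F5. Cross-metathesis of F5 (same ruthenium catalyst as step 11) with (S)-5-allyl-4-methylfuran-2(5H)-one F6, itself made from 13 by asymmetric allylboration with (−)-Ipc2B(allyl) and acid lactonization, gives methyl (13E)-6α,8α-dihydroxy-15-[(2S)-3-methyl-5-oxo-2,5-dihydrofuran-2-yl]labd-13-en-18-oate F7 (the Z isomer formed alongside serves equally). Tetraphenylporphyrin-sensitised photooxygenation of F7 (O2, visible light, CH2Cl2, 0 °C) is the classical Schenck ene reaction. It tolerates the free 8α-OH and gives 17 together with its C13 epimer and the 14-hydroperoxy regioisomers, from which 17 is separated by HPLC (expect roughly a quarter of the mixture).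

Step 3. The CH2OH group next to the cationic centre and the free hydroxyl may slow the epoxide opening or divert it to five-membered-ring or hydride-shift products. The fallback sets out from epoxy alcohol 3 and comes back at triol ketone 5. Alcohol 3 is silylated (TBSCl, imidazole) to the tert-butyldimethylsilyl ether F1, which no longer consumes or chelates the Lewis acid. MeAlCl2 cyclization and the same mild acid work-up give 18-(tert-butyldimethylsilyloxy)-3β,8α-dihydroxy-14,15-dinorlabdan-13-one F2, and Bu4NF in THF removes the silyl group to return 5.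

Step 7. The catalyst may oxidise the tertiary C–H bonds or the ketone, or the acid may bind poorly. The fallback replaces the metal-oxo step by an amidyl-radical 1,5-hydrogen transfer; it sets out from acid 9 and comes back at lactone 10. Acid 9 is converted (isobutyl chloroformate, N-methylmorpholine, then NH3; then N-trimethylsilylimidazole to mask the tertiary alcohol) into 8α-(trimethylsilyloxy)-13-oxo-14,15-dinorlabdan-18-amide F3. Under Barton–Suárez conditions (PhI(OAc)2, I2, visible light, CH2Cl2) the N-iodoamide of F3 gives an amidyl radical that abstracts the peri 6α-hydrogen, and the C6 iodide is displaced by the amide oxygen to give the 18,6α-iminolactone F4. Aqueous acetic acid hydrolyses the imine and the silyl ether of F4 and returns 10.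

**Further compounds**
F1 | step 3 | tert-butyldimethylsilyl ether of epoxy alcohol 3 | CC(C)(C)[Si](C)(C)OC[C@]1(C)O[C@H]1CC/C(C)=C/CC/C(C)=C/CCC(C)=O
F2 | step 3 | 18-(tert-butyldimethylsilyloxy)-3β,8α-dihydroxy-14,15-dinorlabdan-13-one | CC(C)(C)[Si](C)(C)OC[C@]1(C)[C@@H](O)CC[C@@]2(C)[C@H]1CC[C@@](C)(O)[C@@H]2CCC(C)=O
F3 | step 7 | 8α-(trimethylsilyloxy)-13-oxo-14,15-dinorlabdan-18-amide | NC(=O)[C@]1(C)CCC[C@@]2(C)[C@H]1CC[C@@](C)(O[Si](C)(C)C)[C@@H]2CCC(C)=O
F4 | step 7 | 18,6α-iminolactone of F3 (18-imino-8α-(trimethylsilyloxy)-14,15-dinorlabdan-18,6α-olide-13-one) | N=C1[C@]2(C)CCC[C@@]3(C)[C@H]2[C@@H](O1)C[C@@](C)(O[Si](C)(C)C)[C@@H]3CCC(C)=O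
F5 | step 12 | methyl 6α,8α-dihydroxy-15-norlabd-13-en-18-oate | COC(=O)[C@]1(C)CCC[C@@]2(C)[C@H]1[C@@H](O)C[C@@](C)(O)[C@@H]2CCC(C)=C
F6 | step 12 | (S)-5-allyl-4-methylfuran-2(5H)-one | C=CC[C@@H]1OC(=O)C=C1C
F7 | step 12 | methyl (13E)-6α,8α-dihydroxy-15-[(2S)-3-methyl-5-oxo-2,5-dihydrofuran-2-yl]labd-13-en-18-oate | COC(=O)[C@]1(C)CCC[C@@]2(C)[C@H]1[C@@H](O)C[C@@](C)(O)[C@@H]2CC/C(C)=C/C[C@@H]1OC(=O)C=C1C
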